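**Plan**

- Retrosynthetic cuts, in order: the exocyclic C=CH2 (α-methylenation of a C7 arylacetyl ketone), the C7–C(=O) bond (Friedel–Crafts acylation), the C3–C(=O)Ar bond (Weinreb amide plus aryllithium), and finally O1–C7a and C3–C3a of the furan (aryne [3+2] annulation with a β-ketoester iodonium ylide).
- Enabling feature: O1 on C7a and C3 on C3a are ortho neighbours on the benzo ring, and the C4 oxygen sits next to C3a. This is the pattern that nucleophile-then-electrophile addition across 3,5-dimethoxybenzyne delivers, and the C2-aryl/C3-carbonyl pair maps onto an aroylacetate ylide.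
- Forward order: the benzo ring is bought, the furan ring is closed on it in one step, then the C3 aroyl and the C7 arylacetyl groups are attached.
- End game: the methyl ethers are cleaved while the side chain is still saturated, the phenols are carried as silyl ethers through the methylenation, and fluoride releases the target.
- Stereochemistry: the target has no stereocentre and no stereogenic double bond; all selectivity questions are regiochemical.

Key step: step 5

Assumption: the 7-(2-arylacryloyl)-6-hydroxy unit is taken to be stable under neutral or weakly acidic conditions but liable to oxa-Michael ring closure under base and to HBr addition under BBr3, so the enone is made after demethylation and unveiled last with buffered fluoride.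

**Route**

Step 1
Reactants: 1 3,5-dimethoxyphenol
Product: 2 2-bromo-3,5-dimethoxyphenol
Conditions: NBS (1.0 equiv), CH2Cl2, −78 °C → 0 °C
Reagents that add atoms: N-bromosuccinimide, O=C1CCC(=O)N1Br
Why: Electrophilic aromatic bromination, in which hydrogen-bonded delivery of bromine in a non-polar solvent at low temperature should favour the position ortho to the hydroxyl over the crowded C4 between the two methoxyls, with the minor isomer removable by chromatography.

Step 2
Reactants: 2 2-bromo-3,5-dimethoxyphenol
Product: 3 (2-bromo-3,5-dimethoxyphenoxy)trimethylsilane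
Conditions: HMDS, THF, 65 °C; evaporate
Reagents that add atoms: hexamethyldisilazane, C[Si](C)(C)N[Si](C)(C)C
Why: O-Silylation of a phenol with HMDS, whose only by-product is ammonia, so the silyl ether should be usable after simple evaporation.

Step 3
Reactants: 3 (2-bromo-3,5-dimethoxyphenoxy)trimethylsilane
Product: 6 3,5-dimethoxy-2-(trimethylsilyl)phenyl trifluoromethanesulfonate, via 2-lithio-3,5-dimethoxyphenyl trimethylsilyl ether 4 (not isolated), via lithium 3,5-dimethoxy-2-(trimethylsilyl)phenoxide 5 (not isolated)
Conditions: n-BuLi, THF, −100 → −80 °C; then Tf2O, −100 → −78 °C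
Reagents that add atoms: trifluoromethanesulfonic anhydride, FC(F)(F)S(=O)(=O)OS(=O)(=O)C(F)(F)F
Why: Bromine–lithium exchange followed by anionic 1,3 O→C silyl migration (retro-Brook rearrangement) and O-triflation of the resulting phenoxide, the standard entry to ortho-silylaryl triflates.

Step 4
Reactants: 7 methyl 3-(4-methoxyphenyl)-3-oxopropanoate
Product: 8 phenyliodonium ylide of methyl 3-(4-methoxyphenyl)-3-oxopropanoate
Conditions: PhI(OAc)2, KOH, MeOH, 0 °C; precipitate with cold water, store cold and use promptly
Reagents that add atoms: (diacetoxyiodo)benzene, CC(=O)OI(OC(C)=O)c1ccccc1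
Why: Iodonium ylide formation, in which the doubly activated methylene displaces both acetates at iodine under base, the usual preparation of 1,3-dicarbonyl iodonium ylides.

Step 5
Reactants: 6 3,5-dimethoxy-2-(trimethylsilyl)phenyl trifluoromethanesulfonate; 8 phenyliodonium ylide of methyl 3-(4-methoxyphenyl)-3-oxopropanoate
Product: 10 methyl 4,6-dimethoxy-2-(4-methoxyphenyl)benzofuran-3-carboxylate, via 3,5-dimethoxybenzyne 9 (not isolated)
Conditions: CsF (3 equiv), MeCN, rt; 8 in slight excess
Reagents that add atoms: none
Why: Fluoride attacks silicon of 6 and triflate departs, releasing 3,5-dimethoxybenzyne 9, whose triple bond is polarised by the methoxyl flanking one of its termini. The ketone-enolate oxygen of ylide 8 adds to the aryne carbon remote from that methoxyl (the future C7a), so the aryl anion develops at the future C3a, next to the methoxyl, where the C–O dipole stabilises it. The anion then bonds to the iodonium-bearing carbon with loss of iodobenzene, either by direct intramolecular vinylic substitution (formally 5-endo at the sp2 carbon) or by attack at iodine and ligand coupling, and this closes the furan ring as O1–C7a and C3–C3a form. The closest known reaction type is the fluoride-induced [3+2] annulation of arynes with iodonium ylides of 1,3-dicarbonyl compounds, which gives 3-acyl- and 3-alkoxycarbonylbenzofurans. Two selectivities are needed: the orientation on the aryne, secured by the distortion and inductive pull of the adjacent methoxyl, and closure through the ketone oxygen and not the ester oxygen, secured by the much greater enolate character of the aryl ketone, which places the 4-methoxyphenyl on C2 and the ester on C3. No stereocentre is formed.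

Step 6
Reactants: 10 methyl 4,6-dimethoxy-2-(4-methoxyphenyl)benzofuran-3-carboxylate
Product: 11 N,4,6-trimethoxy-2-(4-methoxyphenyl)-N-methylbenzofuran-3-carboxamide
Conditions: MeNH(OMe)·HCl, i-PrMgCl, THF, −20 °C → rt
Reagents that add atoms: N,O-dimethylhydroxylamine hydrochloride, CNOC.Cl
Why: Direct aminolysis of the ester by the chloromagnesium amide of N,O-dimethylhydroxylamine (Weinreb amide synthesis), a nucleophile strong enough for a moderately hindered, vinylogous-carbonate-type ester.

Step 7
Reactants: 11 N,4,6-trimethoxy-2-(4-methoxyphenyl)-N-methylbenzofuran-3-carboxamide; 12 1-bromo-2,4-dimethoxybenzene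
Product: 14 (2,4-dimethoxyphenyl)[4,6-dimethoxy-2-(4-methoxyphenyl)benzofuran-3-yl]methanone, via 2,4-dimethoxyphenyllithium 13 (not isolated)
Conditions: 12, n-BuLi, THF, −78 °C; then 11, −78 → 0 °C; aq. NH4Cl
Reagents that add atoms: none
Why: Bromine–lithium exchange followed by Weinreb ketone synthesis, in which the chelated tetrahedral adduct survives until work-up so that the aryllithium adds only once and the aryl ketone is formed without any electrophilic chemistry on the electron-rich benzofuran.

Step 8
Reactants: 14 (2,4-dimethoxyphenyl)[4,6-dimethoxy-2-(4-methoxyphenyl)benzofuran-3-yl]methanone; 15 4-methoxyphenylacetyl chloride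
Product: 16 1-[3-(2,4-dimethoxybenzoyl)-4,6-dimethoxy-2-(4-methoxyphenyl)benzofuran-7-yl]-2-(4-methoxyphenyl)ethan-1-one
Conditions: SnCl4, CH2Cl2, 0 °C → rt
Reagents that add atoms: none
Why: Friedel–Crafts acylation at C7, the most nucleophilic open position (ortho to O1 and the 6-methoxyl, para to the 4-methoxyl), whereas C5 is buried between two methoxyls and the other rings are less activated or carry the deactivating carbonyl; any chelation-assisted loss of the 6-methyl group would converge in step 9.

Step 9
Reactants: 16 1-[3-(2,4-dimethoxybenzoyl)-4,6-dimethoxy-2-(4-methoxyphenyl)benzofuran-7-yl]-2-(4-methoxyphenyl)ethan-1-one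
Product: 17 1-[3-(2,4-dihydroxybenzoyl)-4,6-dihydroxy-2-(4-hydroxyphenyl)benzofuran-7-yl]-2-(4-hydroxyphenyl)ethan-1-one
Conditions: BBr3 (excess), CH2Cl2, −78 °C → rt; MeOH, then H2O
Reagents that add atoms: none
Why: Lewis-acid cleavage of all six aryl methyl ethers (BBr3 demethylation), carried out while the side chain is still a saturated, acid-stable deoxybenzoin so that no enone is exposed to BBr3 or HBr.

Step 10
Reactants: 17 1-[3-(2,4-dihydroxybenzoyl)-4,6-dihydroxy-2-(4-hydroxyphenyl)benzofuran-7-yl]-2-(4-hydroxyphenyl)ethan-1-one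
Product: 18 hexakis(tert-butyldimethylsilyl) ether of 17
Conditions: TBSCl (excess), imidazole, cat. DMAP, DMF, rt → 40 °C
Reagents that add atoms: tert-butyldimethylsilyl chloride, CC(C)(C)[Si](C)(C)Cl
Why: Phenol silylation under Corey conditions, where imidazole is basic enough to silylate even the hydrogen-bonded ortho-hydroxy ketones but too weak to enolise the benzylic ketone towards O-silylation.

Step 11
Reactants: 18 hexakis(tert-butyldimethylsilyl) ether of 17
Product: 19 1-{3-[2,4-bis(tert-butyldimethylsilyloxy)benzoyl]-4,6-bis(tert-butyldimethylsilyloxy)-2-[4-(tert-butyldimethylsilyloxy)phenyl]benzofuran-7-yl}-2-[4-(tert-butyldimethylsilyloxy)phenyl]prop-2-en-1-one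
Conditions: (CH2O)n, PhNHMe·CF3CO2H, THF, reflux
Reagents that add atoms: paraformaldehyde (as formaldehyde), C=O
Why: Mannich-type α-methylenation (iminium formation, Mannich addition at the doubly activated benzylic α-CH2, β-elimination of N-methylaniline) in a weakly acidic medium that aryl silyl ethers tolerate and in which the silylated, flanked ring positions should not compete.

Step 12
Reactants: 19 hexasilylated 2-arylacryloyl benzofuran
Product: 20 1-[3-(2,4-dihydroxybenzoyl)-4,6-dihydroxy-2-(4-hydroxyphenyl)benzofuran-7-yl]-2-(4-hydroxyphenyl)prop-2-en-1-one (target)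
Conditions: HF·pyridine, pyridine, THF, 0 °C → rt; pH 5–6 buffer work-up
Reagents that add atoms: none
Why: Fluoride-mediated cleavage of the six aryl silyl ethers under buffered acidic conditions, so that no phenoxide is generated that could add to the acryloyl group and the 6-hydroxyl stays hydrogen-bonded to the C7 carbonyl.

**Compound list**

1 | 3,5-dimethoxyphenol | COc1cc(O)cc(OC)c1 | starting material
2 | 2-bromo-3,5-dimethoxyphenol | Oc1cc(OC)cc(OC)c1Br | intermediate
3 | (2-bromo-3,5-dimethoxyphenoxy)trimethylsilane | C[Si](C)(C)Oc1cc(OC)cc(OC)c1Br | intermediate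
4 | 2-lithio-3,5-dimethoxyphenyl trimethylsilyl ether (formed in the flask) | C[Si](C)(C)Oc1cc(OC)cc(OC)c1[Li] | intermediate
5 | lithium 3,5-dimethoxy-2-(trimethylsilyl)phenoxide (formed in the flask) | [Li+].[O-]c1cc(OC)cc(OC)c1[Si](C)(C)C | intermediate
6 | 3,5-dimethoxy-2-(trimethylsilyl)phenyl trifluoromethanesulfonate | COc1cc(OC)c([Si](C)(C)C)c(OS(=O)(=O)C(F)(F)F)c1 | intermediate
7 | methyl 3-(4-methoxyphenyl)-3-oxopropanoate | COC(=O)CC(=O)c1ccc(OC)cc1 | starting material
8 | phenyliodonium ylide of methyl 3-(4-methoxyphenyl)-3-oxopropanoate | COC(=O)[C-]([I+]c1ccccc1)C(=O)c1ccc(OC)cc1 | intermediate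
9 | 3,5-dimethoxybenzyne (formed in the flask) | COC1=CC(OC)=CC#C1 | intermediate
10 | methyl 4,6-dimethoxy-2-(4-methoxyphenyl)benzofuran-3-carboxylate | COC(=O)c1c(-c2ccc(OC)cc2)oc2cc(OC)cc(OC)c12 | intermediate
11 | N,4,6-trimethoxy-2-(4-methoxyphenyl)-N-methylbenzofuran-3-carboxamide | CON(C)C(=O)c1c(-c2ccc(OC)cc2)oc2cc(OC)cc(OC)c12 | intermediate
12 | 1-bromo-2,4-dimethoxybenzene | COc1ccc(Br)c(OC)c1 | starting material
13 | 2,4-dimethoxyphenyllithium (formed in the flask) | [Li]c1ccc(OC)cc1OC | intermediate
14 | (2,4-dimethoxyphenyl)[4,6-dimethoxy-2-(4-methoxyphenyl)benzofuran-3-yl]methanone | COc1ccc(C(=O)c2c(-c3ccc(OC)cc3)oc3cc(OC)cc(OC)c23)c(OC)c1 | intermediate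
15 | 4-methoxyphenylacetyl chloride | COc1ccc(CC(Cl)=O)cc1 | starting material
16 | 1-[3-(2,4-dimethoxybenzoyl)-4,6-dimethoxy-2-(4-methoxyphenyl)benzofuran-7-yl]-2-(4-methoxyphenyl)ethan-1-one | COc1ccc(CC(=O)c2c(OC)cc(OC)c3c(C(=O)c4ccc(OC)cc4OC)c(-c4ccc(OC)cc4)oc23)cc1 | intermediate
17 | 1-[3-(2,4-dihydroxybenzoyl)-4,6-dihydroxy-2-(4-hydroxyphenyl)benzofuran-7-yl]-2-(4-hydroxyphenyl)ethan-1-one | O=C(Cc1ccc(O)cc1)c1c(O)cc(O)c2c(C(=O)c3ccc(O)cc3O)c(-c3ccc(O)cc3)oc12 | intermediate
18 | hexakis(tert-butyldimethylsilyl) ether of 17 | O=C(Cc1ccc(O[Si](C)(C)C(C)(C)C)cc1)c1c(O[Si](C)(C)C(C)(C)C)cc(O[Si](C)(C)C(C)(C)C)c2c(C(=O)c3ccc(O[Si](C)(C)C(C)(C)C)cc3O[Si](C)(C)C(C)(C)C)c(-c3ccc(O[Si](C)(C)C(C)(C)C)cc3)oc12 | intermediate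
19 | hexakis(tert-butyldimethylsilyl) ether of the target (2-arylprop-2-en-1-one) | C=C(C(=O)c1c(O[Si](C)(C)C(C)(C)C)cc(O[Si](C)(C)C(C)(C)C)c2c(C(=O)c3ccc(O[Si](C)(C)C(C)(C)C)cc3O[Si](C)(C)C(C)(C)C)c(-c3ccc(O[Si](C)(C)C(C)(C)C)cc3)oc12)c1ccc(O[Si](C)(C)C(C)(C)C)cc1 | intermediate
20 | 1-[3-(2,4-dihydroxybenzoyl)-4,6-dihydroxy-2-(4-hydroxyphenyl)benzofuran-7-yl]-2-(4-hydroxyphenyl)prop-2-en-1-one | C=C(C(=O)c1c(O)cc(O)c2c(C(=O)c3ccc(O)cc3O)c(-c3ccc(O)cc3)oc12)c1ccc(O)cc1 | target

**Step count**

Total steps: 12. Longest linear sequence: 11 (steps 1–3 and 5–12); step 4 is a one-step branch that joins at step 5.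

**Steps most likely to fail, with fallbacks**

Step 5. The acyclic ylide may lose iodobenzene or be protonated before it meets the short-lived aryne. Addition to the unsymmetrical aryne could also begin at carbon instead of oxygen, which would reverse the orientation and move the methoxyls to C5 and C7. The fallback sets out from 1 and 7 and forms the same two bonds in the opposite polarity sense. Oxidative coupling of the ketoester α-carbon with the ortho carbon of the phenol, catalysed by FeCl3·6H2O with di-tert-butyl peroxide in 1,2-dichloroethane at 100 °C, is followed in the same pot by cyclodehydration of the phenol oxygen onto the aryl ketone. Because the phenol oxygen becomes O1 and the carbon next to it carries the ketoester, the regiochemistry is fixed, and the path returns to the route at 10; no further compound arises on it (new compounds: none F0).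

Step 8. Acylation could spread to C5 or to the dimethoxybenzoyl ring, a second acyl group could enter, or SnCl4 could strip the methyl ether next to the new ketone and complicate the mixture. The fallback sets out from 14 and uses a small, mild electrophile first. Vilsmeier–Haack formylation (POCl3, DMF, then aqueous NaOAc), the best-documented C7 substitution of 4,6-dimethoxybenzofurans, should give 3-(2,4-dimethoxybenzoyl)-4,6-dimethoxy-2-(4-methoxyphenyl)benzofuran-7-carbaldehyde F1. Addition of 4-methoxybenzylmagnesium chloride in THF at −78 °C, where the aldehyde should react ahead of the hindered diaryl ketone, should give racemic 1-[3-(2,4-dimethoxybenzoyl)-4,6-dimethoxy-2-(4-methoxyphenyl)benzofuran-7-yl]-2-(4-methoxyphenyl)ethan-1-ol F2. Dess–Martin oxidation of this benzylic alcohol returns to the route at 16.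

Step 12. During six-fold desilylation the freed 6-hydroxyl may close onto the β-carbon of the acryloyl group (oxa-Michael ring closure to a chromanone), or the unhindered enone may oligomerise under fluoride. The fallback sets out from 19 and keeps the double bond masked until all phenols are free. Conjugate addition of thiophenol (catalytic Et3N, CH2Cl2, rt) should give the racemic hexasilylated 3-(phenylsulfanyl)propan-1-one F3. HF·pyridine then removes the silyl groups without an enone present, giving the racemic hexaphenolic β-phenylsulfanyl ketone F4. Oxidation with one equivalent of mCPBA at −78 °C should give the β-phenylsulfinyl ketone F5 as a mixture of diastereomers. Warming F5 in dioxane or toluene at about 80 °C triggers neutral, thermal syn-elimination of benzenesulfenic acid towards the acidic α-hydrogen and returns to the route at 20.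

Further compounds
F0 | step 5 | none | none
F1 | step 8 | 3-(2,4-dimethoxybenzoyl)-4,6-dimethoxy-2-(4-methoxyphenyl)benzofuran-7-carbaldehyde | O=Cc1c(OC)cc(OC)c2c(C(=O)c3ccc(OC)cc3OC)c(-c3ccc(OC)cc3)oc12
F2 | step 8 | racemic 1-[3-(2,4-dimethoxybenzoyl)-4,6-dimethoxy-2-(4-methoxyphenyl)benzofuran-7-yl]-2-(4-methoxyphenyl)ethan-1-ol | OC(Cc1ccc(OC)cc1)c1c(OC)cc(OC)c2c(C(=O)c3ccc(OC)cc3OC)c(-c3ccc(OC)cc3)oc12
F3 | step 12 | racemic hexakis(tert-butyldimethylsilyl) ether of 1-[3-(2,4-dihydroxybenzoyl)-4,6-dihydroxy-2-(4-hydroxyphenyl)benzofuran-7-yl]-2-(4-hydroxyphenyl)-3-(phenylsulfanyl)propan-1-one | O=C(C(CSc1ccccc1)c1ccc(O[Si](C)(C)C(C)(C)C)cc1)c1c(O[Si](C)(C)C(C)(C)C)cc(O[Si](C)(C)C(C)(C)C)c2c(C(=O)c3ccc(O[Si](C)(C)C(C)(C)C)cc3O[Si](C)(C)C(C)(C)C)c(-c3ccc(O[Si](C)(C)C(C)(C)C)cc3)oc12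
F4 | step 12 | racemic 1-[3-(2,4-dihydroxybenzoyl)-4,6-dihydroxy-2-(4-hydroxyphenyl)benzofuran-7-yl]-2-(4-hydroxyphenyl)-3-(phenylsulfanyl)propan-1-one | O=C(C(CSc1ccccc1)c1ccc(O)cc1)c1c(O)cc(O)c2c(C(=O)c3ccc(O)cc3O)c(-c3ccc(O)cc3)oc12
F5 | step 12 | 1-[3-(2,4-dihydroxybenzoyl)-4,6-dihydroxy-2-(4-hydroxyphenyl)benzofuran-7-yl]-2-(4-hydroxyphenyl)-3-(phenylsulfinyl)propan-1-one (mixture of diastereomers) | O=C(C(CS(=O)c1ccccc1)c1ccc(O)cc1)c1c(O)cc(O)c2c(C(=O)c3ccc(O)cc3O)c(-c3ccc(O)cc3)oc12
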